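The amounts came first: how much D the solution and Q could take up, against how much D was charged.

    L + X ⇌ L.X, settled at all times (K1 = 17 /M)
    L + Q → L.Q (k2 = 13 /M/h)
    L ⇌ X (K3 = 1.7, k3 = 0.15 /h)
    D ⇌ L, rate k4*(cs4 - [L]) while solid is left; crystals form when [L] > cs4 (cs4 = 8.1 mM, k4 = 1.4 /h)

D 0.13 M; Q 2.60 mM; time 15 d

* the state of affairs at 15 d: stopped, and by what, or still going (for what has run out or reacted, a solid counts together with what of it has only dissolved) (it is still moving / forward and back rates have come level / all of D has reacted)
* X at 15 d, in percent of the D charged
* L at 15 d, in percent of the D charged

- percentages count the D that a species holds: one L.X counts as two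
- X is meant together with its L.X
- solid, in amounts per volume of the solution: D
- at the start none of D is in solution
- what has only dissolved of D counts as not reacted
- in an amount of X, one L.X counts as one X
- the reaction counts as stopped when no species that holds the D changes by six tenths of a point or more over the second half of the time
- L means what is dissolved; the solid is not counted in it
- run time (flask): 15 d

I climbed the ladder of times from the fastest rung. L.X stood at balance with L and X at every moment. The gap of L to its solubility came next, closing with a half-life of 0.0206 d, shorter than the 0.121 d relaxation of L and free X, so L lay close to its solubility while X formed. Q followed: against L at solubility its half-life was 0.274 d, longer than that relaxation but shorter than the run of 15 d. The run held 54.7 such half-lives, so I counted the charge of Q, the limiting reagent of its step, as L.Q.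

I then solved both ends. The start was solid D under a solution that held Q and none of D; the end was solid under a solution with L at its solubility of 8.1 mM, and the ladder joined them well inside the run:

L: 8.1 mM

free X: 1.7 × L = 13.8 mM

L.X: 17 /M × L × free X = 1.90 mM

L.Q: 2.60 mM

the demand, the D taken up by the saturated solution in each of its forms, L.X counted twice: 28.3 mM

The demand was 21.8% of the charge, so solid stayed and the reversible steps came level. I reckoned L at 6.23% and X, one L.X counted as one, at 12.1%.

The forecast was that forward and back rates have come level, with L at 6.2% and X at 13.5%, above my X, and its grounds read “counted each L.X as two D in the X percentage”.

The simulation showed that forward and back rates have come level, with X at 12.1% and L at 6.23%.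

In this flask the dissolution of D had 99.5% of its turnover behind it at 3.00 d, sooner than 15 d. The demand of 28.3 mM stood below the charge of 0.13 M, which leaves 78.2% as solid, and D read 78.3% at 15.0 d. The neighbour flask with 0.33 M of D held the same Q, so I gave it the same demand, 8.58% of its charge, and put its L at 2.45% and its X at 4.76%. That neighbour flask gave L at 2.45% and X at 4.75%, with D at 91.4% at 15.0 d.

All constants come from no measurement; the run is a simulation.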